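## Retrosynthetic overview

1. The lactone ring is closed last: the target comes from (15S)-16-acetoxycarnosic acid by catechol oxidation, tautomerisation to the C7 quinone methide and attack of the C20 acid, which sets C7.
2. The C16 acetate comes from ozonolysis, reduction and acetylation of a 13-[(2R,3E)-pent-3-en-2-yl] group.
3. Key C13–C15 bond: aromatic Claisen [3,3] shift of a 12-O-[(2S,3E)-pent-3-en-2-yl] ether, with 1,3-chirality transfer setting C15.
4. The ether comes from Mitsunobu union of benzyl 13-deisopropylcarnosate with (2R,3E)-pent-3-en-2-ol, made in two steps from (R)-but-3-yn-2-ol.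
5. Rings A, B and C with C5 and C10 are bought in (+)-carnosic acid, whose isopropyl group is removed by retro-Friedel–Crafts transalkylation; no carbocycle is built.

Assumption: (+)-carnosic acid (bulk rosemary-extract product) and (R)-but-3-yn-2-ol are taken as purchasable enantiopure starting materials.

The route has not been run; the deisopropylation in step 3 has precedent only on simpler dehydroabietane esters and phenols, not on carnosic acid itself.

## Route

Step 1
Reactants: 1 (R)-but-3-yn-2-ol
Product: 2 (R)-pent-3-yn-2-ol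
Conditions: n-BuLi (2.1 equiv), THF, −78 to 0 °C; MeI (1.05 equiv), −78 °C to rt; H2O quench
Reagents that add atoms: iodomethane, SMILES CI
Why: Double deprotonation gives the alkoxide–acetylide dianion, whose acetylide carbon is methylated selectively (SN2 C-alkylation of a terminal alkyne), and the bought carbinol stereocenter is not touched.

Step 2
Reactants: 2 (R)-pent-3-yn-2-ol
Product: 3 (2R,3E)-pent-3-en-2-ol
Conditions: LiAlH4 (1.5 equiv), THF, 65 °C; H2O/NaOH work-up; careful distillation
Reagents that add atoms: none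
Why: Alkoxide-directed trans-hydroalumination of the propargylic alcohol followed by protonolysis gives the E-allylic alcohol only, with the (R) centre intact.

Step 3
Reactants: 4 (+)-carnosic acid
Product: 5 13-deisopropylcarnosic acid
Conditions: AlCl3 (6 equiv), toluene (solvent and isopropyl acceptor), 0 to 50 °C, Ar; ice/1 M HCl
Reagents that add atoms: none
Why: Retro-Friedel–Crafts transalkylation: ipso-protonation at C13 (ortho to the 12-oxygen) expels the isopropyl cation to toluene, while C10 cannot ionise because it carries the carboxyl group, so the bought C5 and C10 centres stay as they are.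

Step 4
Reactants: 5 13-deisopropylcarnosic acid
Product: 6 benzyl 13-deisopropylcarnosate
Conditions: BnBr (1.05 equiv), KHCO3 (1.2 equiv), DMF, rt, Ar
Reagents that add atoms: benzyl bromide, SMILES BrCc1ccccc1
Why: Chemoselective SN2 O-alkylation of the carboxylate, because bicarbonate deprotonates the acid but not the phenols.

Step 5
Reactants: 6 benzyl 13-deisopropylcarnosate; 3 (2R,3E)-pent-3-en-2-ol
Product: 7 benzyl 11-hydroxy-12-[(2S,3E)-pent-3-en-2-yloxy]podocarpa-8,11,13-trien-20-oate
Conditions: PPh3 (1.3 equiv), DIAD (1.3 equiv), 3 (1.3 equiv), THF, 0 °C to rt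
Reagents that add atoms: none
Why: Mitsunobu etherification: the phenol displaces the activated secondary allylic alcohol by SN2 with inversion, so the (R)-alcohol gives the (S)-ether, and the 12-OH reacts because the 11-OH is hydrogen-bonded to the ester and shielded by C1.

Step 6
Reactants: 7 benzyl 11-hydroxy-12-[(2S,3E)-pent-3-en-2-yloxy]podocarpa-8,11,13-trien-20-oate
Product: 9 benzyl 11,12-dihydroxy-13-[(2R,3E)-pent-3-en-2-yl]podocarpa-8,11,13-trien-20-oate, via ortho-dienone 8 (not isolated)
Conditions: PhNEt2 (degassed), 160 °C, sealed tube, Ar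
Reagents that add atoms: none
Why: Aromatic Claisen [3,3]-sigmatropic rearrangement to C13, the only free ortho position, through a chair with the carbinol methyl equatorial, so the C–O chirality is transferred suprafacially to the new C13–C15 bond ((S)-ether to (R)-C15, E-alkene) before the dienone enolises back to the catechol.

Step 7
Reactants: 9 benzyl 11,12-dihydroxy-13-[(2R,3E)-pent-3-en-2-yl]podocarpa-8,11,13-trien-20-oate
Product: 10 benzyl 11,12-bis(benzyloxy)-13-[(2R,3E)-pent-3-en-2-yl]podocarpa-8,11,13-trien-20-oate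
Conditions: BnBr (2.5 equiv), K2CO3 (3 equiv), DMF, 60 °C, Ar
Reagents that add atoms: benzyl bromide, SMILES BrCc1ccccc1
Why: Williamson etherification of both phenols shields the electron-rich catechol from ozone and from acetylation and installs groups that later leave together with the benzyl ester.

Step 8
Reactants: 10 benzyl 11,12-bis(benzyloxy)-13-[(2R,3E)-pent-3-en-2-yl]podocarpa-8,11,13-trien-20-oate
Product: 12 benzyl 11,12-bis(benzyloxy)-13-[(2S)-1-hydroxypropan-2-yl]podocarpa-8,11,13-trien-20-oate, via C16 aldehyde 11 (not isolated)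
Conditions: O3, CH2Cl2/MeOH 4:1, −78 °C (Sudan red end point); NaBH4, −78 to 0 °C
Reagents that add atoms: ozone, SMILES [O-][O+]=O
Why: Ozonolysis cleaves the only C=C bond and NaBH4 added cold reduces the peroxidic intermediate and the aldehyde at once, so the enolisable 2-arylpropanal never accumulates and C15 keeps its configuration (S only by priority change), while the neopentyl benzyl ester is too hindered to be reduced.

Step 9
Reactants: 12 benzyl 11,12-bis(benzyloxy)-13-[(2S)-1-hydroxypropan-2-yl]podocarpa-8,11,13-trien-20-oate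
Product: 13 benzyl 13-[(2S)-1-acetoxypropan-2-yl]-11,12-bis(benzyloxy)podocarpa-8,11,13-trien-20-oate
Conditions: Ac2O, pyridine, DMAP (cat.), CH2Cl2, 0 °C to rt
Reagents that add atoms: acetic anhydride, SMILES CC(=O)OC(C)=O
Why: DMAP-catalysed acylation of the only free hydroxyl group.

Step 10
Reactants: 13 benzyl 13-[(2S)-1-acetoxypropan-2-yl]-11,12-bis(benzyloxy)podocarpa-8,11,13-trien-20-oate
Product: 14 (15S)-16-acetoxycarnosic acid
Conditions: H2 (1 atm), 10% Pd/C, EtOAc, rt; filter under Ar and use crude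
Reagents that add atoms: none
Why: Hydrogenolysis cleaves the two benzyl ethers and the benzyl ester at their benzylic C–O bonds, while the homobenzylic acetate and the stereocentres are inert.

Step 11
Reactants: 14 (15S)-16-acetoxycarnosic acid
Product: 17 (15S)-16-acetoxycarnosol (target), via ortho-quinone 15 (not isolated), via para-quinone methide 16 (not isolated)
Conditions: Ag2O (2 equiv), Et2O, rt, dark; filter; acetone/H2O, rt, 16 h
Reagents that add atoms: none
Why: Biomimetic oxidative lactonisation as in carnosic acid to carnosol: Ag2O gives the ortho-quinone, which tautomerises through C7–H to the para-quinone methide, and the C20 carboxyl fixed on the β face of C10 adds to C7 (intramolecular oxa-Michael), so the bridged lactone can only form with the C7 configuration of the target.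

## Compound list

1 | (R)-but-3-yn-2-ol | C#C[C@@H](C)O | starting material
2 | (R)-pent-3-yn-2-ol | CC#C[C@@H](C)O | intermediate
3 | (2R,3E)-pent-3-en-2-ol | C/C=C/[C@@H](C)O | intermediate
4 | (+)-carnosic acid, (4aR,10aS)-11,12-dihydroxyabieta-8,11,13-trien-20-oic acid | CC(C)c1cc2c(c(O)c1O)[C@@]1(C(=O)O)CCCC(C)(C)[C@@H]1CC2 | starting material
5 | 13-deisopropylcarnosic acid (11,12-dihydroxypodocarpa-8,11,13-trien-20-oic acid) | Oc1ccc2c(c1O)[C@@]1(C(=O)O)CCCC(C)(C)[C@@H]1CC2 | intermediate
6 | benzyl 13-deisopropylcarnosate (benzyl 11,12-dihydroxypodocarpa-8,11,13-trien-20-oate) | Oc1ccc2c(c1O)[C@@]1(C(=O)OCc3ccccc3)CCCC(C)(C)[C@@H]1CC2 | intermediate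
7 | benzyl 11-hydroxy-12-[(2S,3E)-pent-3-en-2-yloxy]podocarpa-8,11,13-trien-20-oate | C/C=C/[C@H](C)Oc1ccc2c(c1O)[C@@]1(C(=O)OCc3ccccc3)CCCC(C)(C)[C@@H]1CC2 | intermediate
8 | ortho-dienone of the Claisen step: benzyl 11-hydroxy-12-oxo-13-[(2R,3E)-pent-3-en-2-yl]podocarpa-8(14),9(11)-dien-20-oate (transient ring carbon C13 not specified) | C/C=C/[C@@H](C)C1C=C2C(=C(O)C1=O)[C@@]1(C(=O)OCc3ccccc3)CCCC(C)(C)[C@@H]1CC2 | intermediate
9 | benzyl 11,12-dihydroxy-13-[(2R,3E)-pent-3-en-2-yl]podocarpa-8,11,13-trien-20-oate | C/C=C/[C@@H](C)c1cc2c(c(O)c1O)[C@@]1(C(=O)OCc3ccccc3)CCCC(C)(C)[C@@H]1CC2 | intermediate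
10 | benzyl 11,12-bis(benzyloxy)-13-[(2R,3E)-pent-3-en-2-yl]podocarpa-8,11,13-trien-20-oate | C/C=C/[C@@H](C)c1cc2c(c(OCc3ccccc3)c1OCc4ccccc4)[C@@]1(C(=O)OCc5ccccc5)CCCC(C)(C)[C@@H]1CC2 | intermediate
11 | C16 aldehyde: benzyl 11,12-bis(benzyloxy)-13-[(2S)-1-oxopropan-2-yl]podocarpa-8,11,13-trien-20-oate | O=C[C@@H](C)c1cc2c(c(OCc3ccccc3)c1OCc4ccccc4)[C@@]1(C(=O)OCc5ccccc5)CCCC(C)(C)[C@@H]1CC2 | intermediate
12 | benzyl 11,12-bis(benzyloxy)-13-[(2S)-1-hydroxypropan-2-yl]podocarpa-8,11,13-trien-20-oate | OC[C@@H](C)c1cc2c(c(OCc3ccccc3)c1OCc4ccccc4)[C@@]1(C(=O)OCc5ccccc5)CCCC(C)(C)[C@@H]1CC2 | intermediate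
13 | benzyl 13-[(2S)-1-acetoxypropan-2-yl]-11,12-bis(benzyloxy)podocarpa-8,11,13-trien-20-oate | CC(=O)OC[C@@H](C)c1cc2c(c(OCc3ccccc3)c1OCc4ccccc4)[C@@]1(C(=O)OCc5ccccc5)CCCC(C)(C)[C@@H]1CC2 | intermediate
14 | (15S)-16-acetoxycarnosic acid | CC(=O)OC[C@@H](C)c1cc2c(c(O)c1O)[C@@]1(C(=O)O)CCCC(C)(C)[C@@H]1CC2 | intermediate
15 | ortho-quinone of 14 (11,12-dioxo-8,13-diene) | CC(=O)OC[C@@H](C)C1=CC2=C(C(=O)C1=O)[C@@]1(C(=O)O)CCCC(C)(C)[C@@H]1CC2 | intermediate
16 | para-quinone methide of 14 (7,8-ene, 11-hydroxy, 12-oxo) | CC(=O)OC[C@@H](C)C1=CC2=CC[C@H]3C(C)(C)CCC[C@]3(C(=O)O)C2=C(O)C1=O | intermediate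
17 | (15S)-16-acetoxycarnosol, CNP0105472.1 | CC(=O)OC[C@@H](C)c1cc2c(c(O)c1O)[C@@]13CCCC(C)(C)[C@@H]1C[C@@H]2OC3=O | target

## Step count and risks

Total: 11 steps. Longest linear sequence: 9 steps (steps 3 to 11 from carnosic acid; the same length through steps 1, 2 and 5 to 11 from the butynol).

Steps most likely to fail:

**Step 3 (removal of the isopropyl group).** The free acid and catechol bind AlCl3 as an insoluble chelate, and the acid could decarbonylate or the dealkylation could stall. The fallback sets out from 4 and comes back at 5. It masks the acid and the 11-OH together first: DCC in CH2Cl2 closes 4 to carnosic acid 20,11-lactone F1, a neutral, toluene-soluble ortho-hydroxyphenylacetic-type lactone with only the 12-OH free. This is dealkylated under homogeneous Brønsted catalysis (TfOH, toluene, 60 °C) to 13-deisopropylcarnosic acid 20,11-lactone F2. The aryl lactone is then opened with degassed LiOH in aqueous THF and acidified to give 5.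

**Step 5 (Mitsunobu with a secondary allylic alcohol).** The risk is loss of configuration through SN2' attack or ionisation of the symmetric 1,3-dimethylallyl system. The fallback sets out from 6 and comes back at 7, and builds the allyl ether around a carbinol that cannot do either. Mitsunobu reaction of 6 with methyl (R)-lactate (PPh3, DIAD, THF) gives, with clean inversion, benzyl 11-hydroxy-12-[(2S)-1-methoxy-1-oxopropan-2-yloxy]podocarpa-8,11,13-trien-20-oate F3. i-Bu2AlH in CH2Cl2 at −78 °C reduces only the unhindered methyl ester, to benzyl 11-hydroxy-12-[(2S)-1-oxopropan-2-yloxy]podocarpa-8,11,13-trien-20-oate F4. Julia–Kocienski olefination of F4 with 5-(ethylsulfonyl)-1-phenyl-1H-tetrazole and KN(SiMe3)2 (DME, −60 °C to rt) then gives the E-alkene 7. The α-aryloxy aldehyde F4 is itself epimerisable, so it must be used cold and at once.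

**Step 6 (thermal Claisen with a free 11-OH).** At 160 °C the 11-OH may lactonise onto the benzyl ester or the catechol product may oxidise. The fallback sets out from 7 and comes back at 10, and changes the protecting order so that no free catechol is heated. The 11-OH of 7 is capped first (BnBr, K2CO3, DMF, 60 °C) to give benzyl 11-benzyloxy-12-[(2S,3E)-pent-3-en-2-yloxy]podocarpa-8,11,13-trien-20-oate F5. The same [3,3] shift (PhNEt2, 170 °C) then gives benzyl 11-benzyloxy-12-hydroxy-13-[(2R,3E)-pent-3-en-2-yl]podocarpa-8,11,13-trien-20-oate F6. Benzylation of its 12-OH (BnBr, K2CO3, DMF) gives 10.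

Further compounds
F1 | step 3 | carnosic acid 20,11-lactone | CC(C)c1cc2c3c(c1O)OC(=O)[C@@]31CCCC(C)(C)[C@@H]1CC2
F2 | step 3 | 13-deisopropylcarnosic acid 20,11-lactone | Oc1ccc2c3c1OC(=O)[C@@]31CCCC(C)(C)[C@@H]1CC2
F3 | step 5 | benzyl 11-hydroxy-12-[(2S)-1-methoxy-1-oxopropan-2-yloxy]podocarpa-8,11,13-trien-20-oate | COC(=O)[C@H](C)Oc1ccc2c(c1O)[C@@]1(C(=O)OCc3ccccc3)CCCC(C)(C)[C@@H]1CC2
F4 | step 5 | benzyl 11-hydroxy-12-[(2S)-1-oxopropan-2-yloxy]podocarpa-8,11,13-trien-20-oate | O=C[C@H](C)Oc1ccc2c(c1O)[C@@]1(C(=O)OCc3ccccc3)CCCC(C)(C)[C@@H]1CC2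
F5 | step 6 | benzyl 11-benzyloxy-12-[(2S,3E)-pent-3-en-2-yloxy]podocarpa-8,11,13-trien-20-oate | C/C=C/[C@H](C)Oc1ccc2c(c1OCc3ccccc3)[C@@]1(C(=O)OCc4ccccc4)CCCC(C)(C)[C@@H]1CC2
F6 | step 6 | benzyl 11-benzyloxy-12-hydroxy-13-[(2R,3E)-pent-3-en-2-yl]podocarpa-8,11,13-trien-20-oate | C/C=C/[C@@H](C)c1cc2c(c(OCc3ccccc3)c1O)[C@@]1(C(=O)OCc4ccccc4)CCCC(C)(C)[C@@H]1CC2
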